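**Retrosynthetic overview**
1. Target 32 ⇐ 31 (one acid step removes six MOM groups and one acetate) ⇐ Heck coupling of aryl bromide 29 with 4-acetoxystyrene 30; the E-stilbene is made last.
2. Both dihydrobenzofuran rings of 29 (C2–C3 and C2–O bonds, all four stereocentres) ⇐ bis-sulfone 14 + two equivalents of chiral sulfonium benzylide 23 in one flask (new enantioselective double [4+1]); the inner ring, which carries the 3,5-dioxyphenyl group, is written as closing first, then the bromo-bearing ring.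
3. 14 ⇐ bis-carbinol 12 ⇐ two successive aryllithium additions to the same aldehyde 7 (8 + 7 → 9; lithiated 9 + 7 → 12).
4. All three resorcinol rings come from 5-bromoresorcinol (1 → 2 → 5 → 6 → 7); sulfonium salt 22 comes from (2R,5R)-hexane-2,5-diol and 4-hydroxybenzaldehyde.

Assumption 1: the target is taken exactly as drawn, i.e. the trans,trans-(2S,3S,2′S,3′S) trimer with an E-stilbene.
Assumption 2: the (2S,5S)-thiolanium ylide is taken to react on the same face as in its known epoxidations, which maps onto the (2S,3S) series here; if step 15 gives the antipode, the enantiomeric sulfide from (2S,5S)-hexane-2,5-diol is used with nothing else changed.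
Assumption 3: in step 15 the two ring closures are written in the order inner ring first (its phenoxide is the more electron-rich and should expel sulfinate faster); the product does not depend on this order.
Note: metal alkoxides that are only the unprotonated product before quench are not numbered separately.

Step 1
Reactants: 1 5-bromobenzene-1,3-diol
Product: 2 1-bromo-3,5-bis(methoxymethoxy)benzene
Conditions: NaH (2.4 equiv), MOMCl (2.4 equiv), THF/DMF, 0 °C → rt
Reagents that add atoms: chloromethyl methyl ether (MOMCl), COCCl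
Why: Williamson O-alkylation of both phenoxides; MOM later directs the lithiation, survives organolithiums and carbonate base, and is removed in the final acid step.

Step 2
Reactants: 2 1-bromo-3,5-bis(methoxymethoxy)benzene
Product: 5 4-bromo-2,6-bis(methoxymethoxy)benzaldehyde, via [4-bromo-2,6-bis(methoxymethoxy)phenyl]lithium 3 (not isolated), via lithium [4-bromo-2,6-bis(methoxymethoxy)phenyl](dimethylamino)methanolate 4 (not isolated)
Conditions: LDA (1.1 equiv), THF, −78 °C; DMF (2 equiv), −78 → 0 °C; AcOH/H2O quench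
Reagents that add atoms: N,N-dimethylformamide, CN(C)C=O
Why: Directed ortho-metalation: the amide base removes the proton flanked by the two OMOM groups without Br/Li exchange, and formylation of the aryllithium with DMF gives the aldehyde when the hemiaminal alkoxide collapses.

Step 3
Reactants: 5 4-bromo-2,6-bis(methoxymethoxy)benzaldehyde
Product: 6 4-bromo-2-hydroxy-6-(methoxymethoxy)benzaldehyde
Conditions: 3 M aq. HCl, THF, rt, stopped at full conversion of 5
Reagents that add atoms: none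
Why: Acid acetal hydrolysis that stops after one MOM group, because the freed phenol hydrogen-bonds to the formyl group and deactivates the remaining ortho acetal (selective mono-deprotection).

Step 4
Reactants: 6 4-bromo-2-hydroxy-6-(methoxymethoxy)benzaldehyde
Product: 7 4-bromo-2-(methoxymethoxy)-6-(prop-2-en-1-yloxy)benzaldehyde
Conditions: allyl bromide (1.3 equiv), K2CO3 (2 equiv), DMF, rt
Reagents that add atoms: allyl bromide (3-bromoprop-1-ene), C=CCBr
Why: Williamson O-allylation of the phenol gives a neutral aldehyde for organolithium additions; the allyl ether is orthogonal to MOM and is removed later with Pd(0) without touching the aryl bromide.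

Step 5
Reactants: 2 1-bromo-3,5-bis(methoxymethoxy)benzene; 7 4-bromo-2-(methoxymethoxy)-6-(prop-2-en-1-yloxy)benzaldehyde
Product: 9 rac-[4-bromo-2-(methoxymethoxy)-6-(prop-2-en-1-yloxy)phenyl][3,5-bis(methoxymethoxy)phenyl]methanol, via [3,5-bis(methoxymethoxy)phenyl]lithium 8 (not isolated)
Conditions: 2 (1.2 equiv), n-BuLi (1.2 equiv), THF, −78 °C, 20 min; 7 (1.0 equiv) in THF, −78 → −20 °C; AcOH
Reagents that add atoms: none
Why: Br/Li exchange (faster than ortho-lithiation at −78 °C) followed by 1,2-addition of the aryllithium to the aldehyde, which outpaces ArLi/ArBr exchange; the racemic carbinol centre becomes sp2 in step 15.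

Step 6
Reactants: 9 rac-[4-bromo-2-(methoxymethoxy)-6-(prop-2-en-1-yloxy)phenyl][3,5-bis(methoxymethoxy)phenyl]methanol; 7 4-bromo-2-(methoxymethoxy)-6-(prop-2-en-1-yloxy)benzaldehyde
Product: 12 [4-bromo-2-(methoxymethoxy)-6-(prop-2-en-1-yloxy)phenyl]{4-[[3,5-bis(methoxymethoxy)phenyl](hydroxy)methyl]-3-(methoxymethoxy)-5-(prop-2-en-1-yloxy)phenyl}methanol (mixture of diastereomers), via lithium [4-bromo-2-(methoxymethoxy)-6-(prop-2-en-1-yloxy)phenyl][3,5-bis(methoxymethoxy)phenyl]methanolate 10 (not isolated), via lithium [3,5-bis(methoxymethoxy)phenyl][4-lithio-2-(methoxymethoxy)-6-(prop-2-en-1-yloxy)phenyl]methanolate 11 (not isolated)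
Conditions: 9, n-BuLi (1.0 equiv; O-lithiation), then n-BuLi (1.1 equiv; Br/Li exchange), THF, −78 °C, 20 min; 7 (1.2 equiv), −78 → −20 °C; AcOH
Reagents that add atoms: none
Why: O–H deprotonation and then Br/Li exchange are both faster at −78 °C than metalation of the allyl or MOM ethers, and the alkoxide-bearing aryllithium adds 1,2 to the neutral aldehyde; both carbinol centres are erased in step 15, so the diastereomer mixture is carried on.

Step 7
Reactants: 12 [4-bromo-2-(methoxymethoxy)-6-(prop-2-en-1-yloxy)phenyl]{4-[[3,5-bis(methoxymethoxy)phenyl](hydroxy)methyl]-3-(methoxymethoxy)-5-(prop-2-en-1-yloxy)phenyl}methanol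
Product: 13 5-bromo-2-[{4-[[3,5-bis(methoxymethoxy)phenyl](hydroxy)methyl]-3-hydroxy-5-(methoxymethoxy)phenyl}(hydroxy)methyl]-3-(methoxymethoxy)phenol (mixture of diastereomers)
Conditions: Pd(PPh3)4 (5 mol%), morpholine (6 equiv), THF, degassed, rt
Reagents that add atoms: none
Why: Tsuji–Trost deallylation: Pd(0) ionises both aryl allyl ethers to π-allyl complexes that morpholine captures; at rt the electron-rich aryl bromide does not undergo oxidative addition to Pd(PPh3)4, and the MOM ethers and carbinols are untouched.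

Step 8
Reactants: 13 5-bromo-2-[{4-[[3,5-bis(methoxymethoxy)phenyl](hydroxy)methyl]-3-hydroxy-5-(methoxymethoxy)phenyl}(hydroxy)methyl]-3-(methoxymethoxy)phenol
Product: 14 5-bromo-2-[{4-[[3,5-bis(methoxymethoxy)phenyl](4-methylbenzenesulfonyl)methyl]-3-hydroxy-5-(methoxymethoxy)phenyl}(4-methylbenzenesulfonyl)methyl]-3-(methoxymethoxy)phenol (mixture of diastereomers)
Conditions: p-TolSO2H (3 equiv, freshly liberated), CH2Cl2, rt
Reagents that add atoms: 4-methylbenzenesulfinic acid, Cc1ccc(S(=O)O)cc1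
Why: SN1 sulfonylation at both carbinols: each is doubly benzylic with an ortho-hydroxy, ortho-alkoxy aryl ring, ionises under the weak acid and is captured at sulfur by sulfinate, giving a bench-stable double o-quinone methide precursor that base can trigger; aryl MOM ethers tolerate the weak acid.

Step 9
Reactants: 15 (2R,5R)-hexane-2,5-diol
Product: 16 (2R,5R)-hexane-2,5-diyl dimethanesulfonate
Conditions: MsCl (2.3 equiv), Et3N (3 equiv), CH2Cl2, 0 °C
Reagents that add atoms: methanesulfonyl chloride, CS(=O)(=O)Cl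
Why: O-sulfonylation of both secondary alcohols with retention at carbon, activating them for displacement.

Step 10
Reactants: 16 (2R,5R)-hexane-2,5-diyl dimethanesulfonate
Product: 17 (2S,5S)-2,5-dimethylthiolane
Conditions: Na2S·9H2O (1.2 equiv), DMSO, rt; distilled
Reagents that add atoms: sodium sulfide, [Na+].[Na+].[S-2]
Why: Double SN2 thioetherification (inter- then intramolecular), each with clean inversion, converts the (R,R)-dimesylate into the C2-symmetric (S,S)-sulfide.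

Step 11
Reactants: 18 4-hydroxybenzaldehyde
Product: 19 4-(methoxymethoxy)benzaldehyde
Conditions: NaH (1.1 equiv), MOMCl (1.1 equiv), THF/DMF, 0 °C → rt
Reagents that add atoms: chloromethyl methyl ether (MOMCl), COCCl
Why: Williamson O-alkylation of the phenoxide.

Step 12
Reactants: 19 4-(methoxymethoxy)benzaldehyde
Product: 20 [4-(methoxymethoxy)phenyl]methanol
Conditions: NaBH4 (0.3 equiv), MeOH, 0 °C
Reagents that add atoms: none
Why: Borohydride reduction of the aldehyde; the MOM ether is inert.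

Step 13
Reactants: 20 [4-(methoxymethoxy)phenyl]methanol
Product: 21 1-(bromomethyl)-4-(methoxymethoxy)benzene
Conditions: CBr4 (1.2 equiv), PPh3 (1.2 equiv), CH2Cl2, 0 °C; used at once
Reagents that add atoms: carbon tetrabromide, BrC(Br)(Br)Br
Why: Appel bromination under neutral conditions, so the acid-labile MOM ether is kept.

Step 14
Reactants: 17 (2S,5S)-2,5-dimethylthiolane; 21 1-(bromomethyl)-4-(methoxymethoxy)benzene
Product: 22 (2S,5S)-1-{[4-(methoxymethoxy)phenyl]methyl}-2,5-dimethylthiolan-1-ium tetrafluoroborate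
Conditions: NaBF4 (3 equiv), CH2Cl2/H2O (1:1), rt; precipitated from Et2O
Reagents that add atoms: sodium tetrafluoroborate, [Na+].F[B-](F)(F)F
Why: S-alkylation of the sulfide by the reactive benzylic bromide with anion metathesis to the non-nucleophilic BF4 salt; the C2-symmetric sulfide gives a single sulfonium salt with no stereogenic sulfur.

Step 15
Reactants: 14 5-bromo-2-[{4-[[3,5-bis(methoxymethoxy)phenyl](4-methylbenzenesulfonyl)methyl]-3-hydroxy-5-(methoxymethoxy)phenyl}(4-methylbenzenesulfonyl)methyl]-3-(methoxymethoxy)phenol; 22 (2S,5S)-1-{[4-(methoxymethoxy)phenyl]methyl}-2,5-dimethylthiolan-1-ium tetrafluoroborate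
Product: 29 (2S,3S)-6-bromo-3-{(2S,3S)-3-[3,5-bis(methoxymethoxy)phenyl]-4-(methoxymethoxy)-2-[4-(methoxymethoxy)phenyl]-2,3-dihydro-1-benzofuran-6-yl}-4-(methoxymethoxy)-2-[4-(methoxymethoxy)phenyl]-2,3-dihydro-1-benzofuran, via [(2S,5S)-2,5-dimethylthiolan-1-ium-1-yl][4-(methoxymethoxy)phenyl]methanide 23 (not isolated), via 6-{[3,5-bis(methoxymethoxy)phenyl]methylidene}-3-{[4-bromo-2-hydroxy-6-(methoxymethoxy)phenyl](4-methylbenzenesulfonyl)methyl}-5-(methoxymethoxy)cyclohexa-2,4-dien-1-one 24 (not isolated), via 5-{[4-bromo-2-hydroxy-6-(methoxymethoxy)phenyl](4-methylbenzenesulfonyl)methyl}-2-{(1S,2R)-1-[3,5-bis(methoxymethoxy)phenyl]-2-[(2S,5S)-2,5-dimethylthiolan-1-ium-1-yl]-2-[4-(methoxymethoxy)phenyl]ethyl}-3-(methoxymethoxy)phenolate 25 (not isolated), via 5-bromo-2-[{(2S,3S)-3-[3,5-bis(methoxymethoxy)phenyl]-4-(methoxymethoxy)-2-[4-(methoxymethoxy)phenyl]-2,3-dihydro-1-benzofuran-6-yl}(4-methylbenzenesulfonyl)methyl]-3-(methoxymethoxy)phenol 26 (not isolated), via 3-bromo-6-({(2S,3S)-3-[3,5-bis(methoxymethoxy)phenyl]-4-(methoxymethoxy)-2-[4-(methoxymethoxy)phenyl]-2,3-dihydro-1-benzofuran-6-yl}methylidene)-5-(methoxymethoxy)cyclohexa-2,4-dien-1-one 27 (not isolated), via 5-bromo-2-{(1S,2R)-1-{(2S,3S)-3-[3,5-bis(methoxymethoxy)phenyl]-4-(methoxymethoxy)-2-[4-(methoxymethoxy)phenyl]-2,3-dihydro-1-benzofuran-6-yl}-2-[(2S,5S)-2,5-dimethylthiolan-1-ium-1-yl]-2-[4-(methoxymethoxy)phenyl]ethyl}-3-(methoxymethoxy)phenolate 28 (not isolated)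
Conditions: 22 (2.8 equiv), Cs2CO3 (6 equiv), MeCN/CH2Cl2 (1:1), −20 °C → rt; sulfide 17 recovered
Reagents that add atoms: none
Why: Proposed new method: enantioselective double formal [4+1] annulation in which Cs2CO3 deprotonates 22 to the semi-stabilised ylide 23 and releases an o-quinone methide at each sulfone in turn by E1cB loss of sulfinate (24 first, then 27 from the mono-annulated sulfone 26); each time the ylide's irreversible, rearomatising 1,4-addition through the aryl/aryl-anti transition state gives a betaine (25, then 28) whose phenoxide displaces the sulfide by 5-exo-tet SN2 with inversion, so the chiral sulfide's control of the ylide face sets C2 and the anti addition sets C3 of each trans-(2S,3S) ring, the two remote sites being set independently under reagent control so that a mis-set ring gives a separable diastereomer and raises the ee of 29; the closest known reactions are the [4+1] annulations of o-quinone methides with carbonyl-stabilised sulfur ylides and the chiral-sulfide benzylide epoxidations and aziridinations, whereas a non-racemic aryl-substituted ylide on an o-quinone methide giving 2,3-diaryl products has not been shown.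

Step 16
Reactants: 29 (2S,3S)-6-bromo-3-{(2S,3S)-3-[3,5-bis(methoxymethoxy)phenyl]-4-(methoxymethoxy)-2-[4-(methoxymethoxy)phenyl]-2,3-dihydro-1-benzofuran-6-yl}-4-(methoxymethoxy)-2-[4-(methoxymethoxy)phenyl]-2,3-dihydro-1-benzofuran; 30 4-ethenylphenyl acetate (4-acetoxystyrene)
Product: 31 4-[(E)-2-{(2S,3S)-3-{(2S,3S)-3-[3,5-bis(methoxymethoxy)phenyl]-4-(methoxymethoxy)-2-[4-(methoxymethoxy)phenyl]-2,3-dihydro-1-benzofuran-6-yl}-4-(methoxymethoxy)-2-[4-(methoxymethoxy)phenyl]-2,3-dihydro-1-benzofuran-6-yl}ethenyl]phenyl acetate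
Conditions: Pd2(dba)3 (2.5 mol%), [HP(t-Bu)3]BF4 (10 mol%), Cy2NMe (1.5 equiv), 30 (1.5 equiv), 1,4-dioxane, 80 °C
Reagents that add atoms: none
Why: Mizoroki–Heck reaction; syn-carbopalladation and syn-β-hydride elimination give the E-stilbene, and the hindered amine base leaves the acetate, the MOM ethers and the four stereocentres untouched.

Step 17
Reactants: 31 4-[(E)-2-{(2S,3S)-3-{(2S,3S)-3-[3,5-bis(methoxymethoxy)phenyl]-4-(methoxymethoxy)-2-[4-(methoxymethoxy)phenyl]-2,3-dihydro-1-benzofuran-6-yl}-4-(methoxymethoxy)-2-[4-(methoxymethoxy)phenyl]-2,3-dihydro-1-benzofuran-6-yl}ethenyl]phenyl acetate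
Product: 32 5-[(2S,3S)-4-hydroxy-6-{(2S,3S)-4-hydroxy-2-(4-hydroxyphenyl)-6-[(E)-2-(4-hydroxyphenyl)ethenyl]-2,3-dihydro-1-benzofuran-3-yl}-2-(4-hydroxyphenyl)-2,3-dihydro-1-benzofuran-3-yl]benzene-1,3-diol (CNP0248228.2)
Conditions: HCl (1.25 M in MeOH)/THF (1:1), degassed, 40 °C; NaHCO3 work-up
Reagents that add atoms: none
Why: Acid-catalysed transacetalisation of the six MOM ethers and transesterification of the aryl acetate, with methanol trapping the formaldehyde equivalents; the trans rings are the thermodynamic isomers, so no stereocentre is lost even if a C2–O bond ionises reversibly.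

**Compound list**
1 | 5-bromobenzene-1,3-diol | Oc1cc(O)cc(Br)c1 | starting material
2 | 1-bromo-3,5-bis(methoxymethoxy)benzene | COCOc1cc(OCOC)cc(Br)c1 | intermediate
3 | [4-bromo-2,6-bis(methoxymethoxy)phenyl]lithium | [Li]c1c(OCOC)cc(Br)cc1OCOC | intermediate
4 | lithium [4-bromo-2,6-bis(methoxymethoxy)phenyl](dimethylamino)methanolate | [Li]OC(N(C)C)c1c(OCOC)cc(Br)cc1OCOC | intermediate
5 | 4-bromo-2,6-bis(methoxymethoxy)benzaldehyde | COCOc1cc(Br)cc(OCOC)c1C=O | intermediate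
6 | 4-bromo-2-hydroxy-6-(methoxymethoxy)benzaldehyde | COCOc1cc(Br)cc(O)c1C=O | intermediate
7 | 4-bromo-2-(methoxymethoxy)-6-(prop-2-en-1-yloxy)benzaldehyde | C=CCOc1cc(Br)cc(OCOC)c1C=O | intermediate
8 | [3,5-bis(methoxymethoxy)phenyl]lithium | [Li]c1cc(OCOC)cc(OCOC)c1 | intermediate
9 | rac-[4-bromo-2-(methoxymethoxy)-6-(prop-2-en-1-yloxy)phenyl][3,5-bis(methoxymethoxy)phenyl]methanol | COCOc1cc(OCOC)cc(C(O)c2c(OCC=C)cc(Br)cc2OCOC)c1 | intermediate
10 | lithium [4-bromo-2-(methoxymethoxy)-6-(prop-2-en-1-yloxy)phenyl][3,5-bis(methoxymethoxy)phenyl]methanolate | [Li]OC(c1cc(OCOC)cc(OCOC)c1)c1c(OCC=C)cc(Br)cc1OCOC | intermediate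
11 | lithium [3,5-bis(methoxymethoxy)phenyl][4-lithio-2-(methoxymethoxy)-6-(prop-2-en-1-yloxy)phenyl]methanolate | [Li]OC(c1cc(OCOC)cc(OCOC)c1)c1c(OCC=C)cc([Li])cc1OCOC | intermediate
12 | [4-bromo-2-(methoxymethoxy)-6-(prop-2-en-1-yloxy)phenyl]{4-[[3,5-bis(methoxymethoxy)phenyl](hydroxy)methyl]-3-(methoxymethoxy)-5-(prop-2-en-1-yloxy)phenyl}methanol (mixture of diastereomers) | COCOc1cc(OCOC)cc(C(O)c2c(OCC=C)cc(C(O)c3c(OCC=C)cc(Br)cc3OCOC)cc2OCOC)c1 | intermediate
13 | 5-bromo-2-[{4-[[3,5-bis(methoxymethoxy)phenyl](hydroxy)methyl]-3-hydroxy-5-(methoxymethoxy)phenyl}(hydroxy)methyl]-3-(methoxymethoxy)phenol (mixture of diastereomers) | COCOc1cc(OCOC)cc(C(O)c2c(O)cc(C(O)c3c(O)cc(Br)cc3OCOC)cc2OCOC)c1 | intermediate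
14 | 5-bromo-2-[{4-[[3,5-bis(methoxymethoxy)phenyl](4-methylbenzenesulfonyl)methyl]-3-hydroxy-5-(methoxymethoxy)phenyl}(4-methylbenzenesulfonyl)methyl]-3-(methoxymethoxy)phenol (mixture of diastereomers) | Cc1ccc(S(=O)(=O)C(c2cc(OCOC)cc(OCOC)c2)c2c(O)cc(C(c3c(O)cc(Br)cc3OCOC)S(=O)(=O)c3ccc(C)cc3)cc2OCOC)cc1 | intermediate
15 | (2R,5R)-hexane-2,5-diol | C[C@@H](O)CC[C@@H](C)O | starting material
16 | (2R,5R)-hexane-2,5-diyl dimethanesulfonate | C[C@@H](OS(C)(=O)=O)CC[C@@H](C)OS(C)(=O)=O | intermediate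
17 | (2S,5S)-2,5-dimethylthiolane | C[C@H]1CC[C@H](C)S1 | intermediate
18 | 4-hydroxybenzaldehyde | O=Cc1ccc(O)cc1 | starting material
19 | 4-(methoxymethoxy)benzaldehyde | COCOc1ccc(C=O)cc1 | intermediate
20 | [4-(methoxymethoxy)phenyl]methanol | COCOc1ccc(CO)cc1 | intermediate
21 | 1-(bromomethyl)-4-(methoxymethoxy)benzene | COCOc1ccc(CBr)cc1 | intermediate
22 | (2S,5S)-1-{[4-(methoxymethoxy)phenyl]methyl}-2,5-dimethylthiolan-1-ium tetrafluoroborate | C[C@H]1CC[C@H](C)[S+]1Cc1ccc(OCOC)cc1.F[B-](F)(F)F | intermediate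
23 | [(2S,5S)-2,5-dimethylthiolan-1-ium-1-yl][4-(methoxymethoxy)phenyl]methanide (sulfonium ylide) | C[C@H]1CC[C@H](C)[S+]1[CH-]c1ccc(OCOC)cc1 | intermediate
24 | 6-{[3,5-bis(methoxymethoxy)phenyl]methylidene}-3-{[4-bromo-2-hydroxy-6-(methoxymethoxy)phenyl](4-methylbenzenesulfonyl)methyl}-5-(methoxymethoxy)cyclohexa-2,4-dien-1-one (first o-quinone methide) | O=C1C=C(C(c2c(O)cc(Br)cc2OCOC)S(=O)(=O)c2ccc(C)cc2)C=C(OCOC)C1=Cc1cc(OCOC)cc(OCOC)c1 | intermediate
25 | 5-{[4-bromo-2-hydroxy-6-(methoxymethoxy)phenyl](4-methylbenzenesulfonyl)methyl}-2-{(1S,2R)-1-[3,5-bis(methoxymethoxy)phenyl]-2-[(2S,5S)-2,5-dimethylthiolan-1-ium-1-yl]-2-[4-(methoxymethoxy)phenyl]ethyl}-3-(methoxymethoxy)phenolate (first betaine) | C[C@H]1CC[C@H](C)[S+]1[C@@H](c1ccc(OCOC)cc1)[C@H](c1c([O-])cc(C(c2c(O)cc(Br)cc2OCOC)S(=O)(=O)c2ccc(C)cc2)cc1OCOC)c1cc(OCOC)cc(OCOC)c1 | intermediate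
26 | 5-bromo-2-[{(2S,3S)-3-[3,5-bis(methoxymethoxy)phenyl]-4-(methoxymethoxy)-2-[4-(methoxymethoxy)phenyl]-2,3-dihydro-1-benzofuran-6-yl}(4-methylbenzenesulfonyl)methyl]-3-(methoxymethoxy)phenol (mono-annulated sulfone, both epimers at the sulfonyl carbon) | Cc1ccc(S(=O)(=O)C(c2cc(OCOC)c3c(c2)O[C@H](c2ccc(OCOC)cc2)[C@H]3c2cc(OCOC)cc(OCOC)c2)c2c(O)cc(Br)cc2OCOC)cc1 | intermediate
27 | 3-bromo-6-({(2S,3S)-3-[3,5-bis(methoxymethoxy)phenyl]-4-(methoxymethoxy)-2-[4-(methoxymethoxy)phenyl]-2,3-dihydro-1-benzofuran-6-yl}methylidene)-5-(methoxymethoxy)cyclohexa-2,4-dien-1-one (second o-quinone methide) | O=C1C=C(Br)C=C(OCOC)C1=Cc1cc(OCOC)c2c(c1)O[C@H](c1ccc(OCOC)cc1)[C@H]2c1cc(OCOC)cc(OCOC)c1 | intermediate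
28 | 5-bromo-2-{(1S,2R)-1-{(2S,3S)-3-[3,5-bis(methoxymethoxy)phenyl]-4-(methoxymethoxy)-2-[4-(methoxymethoxy)phenyl]-2,3-dihydro-1-benzofuran-6-yl}-2-[(2S,5S)-2,5-dimethylthiolan-1-ium-1-yl]-2-[4-(methoxymethoxy)phenyl]ethyl}-3-(methoxymethoxy)phenolate (second betaine) | C[C@H]1CC[C@H](C)[S+]1[C@@H](c1ccc(OCOC)cc1)[C@H](c1c([O-])cc(Br)cc1OCOC)c1cc(OCOC)c2c(c1)O[C@H](c1ccc(OCOC)cc1)[C@H]2c1cc(OCOC)cc(OCOC)c1 | intermediate
29 | (2S,3S)-6-bromo-3-{(2S,3S)-3-[3,5-bis(methoxymethoxy)phenyl]-4-(methoxymethoxy)-2-[4-(methoxymethoxy)phenyl]-2,3-dihydro-1-benzofuran-6-yl}-4-(methoxymethoxy)-2-[4-(methoxymethoxy)phenyl]-2,3-dihydro-1-benzofuran | Brc1cc(OCOC)c2c(c1)O[C@H](c1ccc(OCOC)cc1)[C@H]2c1cc(OCOC)c2c(c1)O[C@H](c1ccc(OCOC)cc1)[C@H]2c1cc(OCOC)cc(OCOC)c1 | intermediate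
30 | 4-ethenylphenyl acetate (4-acetoxystyrene) | CC(=O)Oc1ccc(C=C)cc1 | starting material
31 | 4-[(E)-2-{(2S,3S)-3-{(2S,3S)-3-[3,5-bis(methoxymethoxy)phenyl]-4-(methoxymethoxy)-2-[4-(methoxymethoxy)phenyl]-2,3-dihydro-1-benzofuran-6-yl}-4-(methoxymethoxy)-2-[4-(methoxymethoxy)phenyl]-2,3-dihydro-1-benzofuran-6-yl}ethenyl]phenyl acetate | CC(=O)Oc1ccc(/C=C/c2cc(OCOC)c3c(c2)O[C@H](c2ccc(OCOC)cc2)[C@H]3c2cc(OCOC)c3c(c2)O[C@H](c2ccc(OCOC)cc2)[C@H]3c2cc(OCOC)cc(OCOC)c2)cc1 | intermediate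
32 | 5-[(2S,3S)-4-hydroxy-6-{(2S,3S)-4-hydroxy-2-(4-hydroxyphenyl)-6-[(E)-2-(4-hydroxyphenyl)ethenyl]-2,3-dihydro-1-benzofuran-3-yl}-2-(4-hydroxyphenyl)-2,3-dihydro-1-benzofuran-3-yl]benzene-1,3-diol | Oc1ccc(/C=C/c2cc(O)c3c(c2)O[C@H](c2ccc(O)cc2)[C@H]3c2cc(O)c3c(c2)O[C@H](c2ccc(O)cc2)[C@H]3c2cc(O)cc(O)c2)cc1 | target

**Totals**
Total step count: 17. Longest linear sequence: 11 steps (1, 2, 3, 4, 5, 6, 7, 8, 15, 16, 17 from 5-bromoresorcinol).

**Three steps most likely to fail**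

Step 15 (proposed new double [4+1]). The risks are a kinetic cis/trans ratio in the irreversible ylide addition, O-benzylation of a phenoxide by the sulfonium salt, an untested level and sense of induction with alkoxy-substituted o-quinone methides, and the need for both annulations to succeed in one flask. The fallback uses known chemistry, sets out from 13 and comes back at 29. Both phenols of 13 are O-alkylated with bromide 21 (K2CO3, DMF, rt) to give [4-bromo-2-(methoxymethoxy)-6-{[4-(methoxymethoxy)phenyl]methoxy}phenyl]{4-[[3,5-bis(methoxymethoxy)phenyl](hydroxy)methyl]-3-(methoxymethoxy)-5-{[4-(methoxymethoxy)phenyl]methoxy}phenyl}methanol F1. Dess–Martin oxidation of both carbinols gives [4-bromo-2-(methoxymethoxy)-6-{[4-(methoxymethoxy)phenyl]methoxy}phenyl]{4-[3,5-bis(methoxymethoxy)benzoyl]-3-(methoxymethoxy)-5-{[4-(methoxymethoxy)phenyl]methoxy}phenyl}methanone F2. Forcing condensation with hydrazine hydrate (EtOH, cat. AcOH, 90 °C, sealed) gives the bis-hydrazone of that diketone F3. MnO2 in CH2Cl2 oxidises it to the bis(diaryldiazomethane) F4, which is not isolated. F4 undergoes the known Rh(II)-catalysed enantioselective intramolecular C–H insertion of a donor/donor carbene into a benzylic ether C–H, here at both sites (Rh2(R-PTAD)4 or its antipode, whichever gives 3S). This gives the cis,cis compound (2R,3S)-6-bromo-3-{(2R,3S)-3-[3,5-bis(methoxymethoxy)phenyl]-4-(methoxymethoxy)-2-[4-(methoxymethoxy)phenyl]-2,3-dihydro-1-benzofuran-6-yl}-4-(methoxymethoxy)-2-[4-(methoxymethoxy)phenyl]-2,3-dihydro-1-benzofuran F5. HCl/MeOH at 50 °C removes the MOM groups and epimerises both C2 centres through the p-hydroxybenzylic cations to the all-trans hexaphenol 5-[(2S,3S)-6-{(2S,3S)-6-bromo-4-hydroxy-2-(4-hydroxyphenyl)-2,3-dihydro-1-benzofuran-3-yl}-4-hydroxy-2-(4-hydroxyphenyl)-2,3-dihydro-1-benzofuran-3-yl]benzene-1,3-diol F6. Re-protection with MOMCl/i-Pr2NEt returns 29.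

Step 6 (addition of the alkoxide-bearing aryllithium 11 to aldehyde 7). The risks are proton quench of the aryllithium by unreacted carbinol, poor solubility of the dianion, and competing metalation of the allyl ether. The fallback masks the carbinol before the exchange; it sets out from 9 and comes back at 12. Carbinol 9 is silylated (TESCl, imidazole, DMF, rt) to {[4-bromo-2-(methoxymethoxy)-6-(prop-2-en-1-yloxy)phenyl][3,5-bis(methoxymethoxy)phenyl]methoxy}(triethyl)silane F7. Br/Li exchange (n-BuLi, 1.05 equiv, THF, −78 °C) gives triethyl{[4-lithio-2-(methoxymethoxy)-6-(prop-2-en-1-yloxy)phenyl][3,5-bis(methoxymethoxy)phenyl]methoxy}silane F8, which is not isolated. It adds to aldehyde 7 to give [4-bromo-2-(methoxymethoxy)-6-(prop-2-en-1-yloxy)phenyl]{4-[[3,5-bis(methoxymethoxy)phenyl][(triethylsilyl)oxy]methyl]-3-(methoxymethoxy)-5-(prop-2-en-1-yloxy)phenyl}methanol F9. TBAF in THF at 0 °C removes the silyl group and returns 12.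

Step 7 (double deallylation to the free tetraol 13). The risks are loss of the aryl bromide to Pd(0) and decomposition of 13, which carries two o-hydroxybenzhydrol units that readily form o-quinone methides on silica or with traces of acid. The fallback reverses the order so that 13 is never made; it sets out from 12 and comes back at 14. Bis-carbinol 12 is sulfonylated first (p-TolSO2H, CH2Cl2, rt; the 2,6-dialkoxyaryl carbinols ionise without a free phenol) to give 5-bromo-2-[{4-[[3,5-bis(methoxymethoxy)phenyl](4-methylbenzenesulfonyl)methyl]-3-(methoxymethoxy)-5-(prop-2-en-1-yloxy)phenyl}(4-methylbenzenesulfonyl)methyl]-1-(methoxymethoxy)-3-(prop-2-en-1-yloxy)benzene F10. Pd(PPh3)4 (5 mol%) with sodium 4-methylbenzenesulfinate as the allyl acceptor in THF/MeOH at rt then removes both allyl groups and returns 14.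

**Further compounds**
F1 | step 15 | [4-bromo-2-(methoxymethoxy)-6-{[4-(methoxymethoxy)phenyl]methoxy}phenyl]{4-[[3,5-bis(methoxymethoxy)phenyl](hydroxy)methyl]-3-(methoxymethoxy)-5-{[4-(methoxymethoxy)phenyl]methoxy}phenyl}methanol | COCOc1cc(OCOC)cc(C(O)c2c(OCc3ccc(OCOC)cc3)cc(C(O)c3c(OCc4ccc(OCOC)cc4)cc(Br)cc3OCOC)cc2OCOC)c1
F2 | step 15 | [4-bromo-2-(methoxymethoxy)-6-{[4-(methoxymethoxy)phenyl]methoxy}phenyl]{4-[3,5-bis(methoxymethoxy)benzoyl]-3-(methoxymethoxy)-5-{[4-(methoxymethoxy)phenyl]methoxy}phenyl}methanone | COCOc1cc(OCOC)cc(C(=O)c2c(OCc3ccc(OCOC)cc3)cc(C(=O)c3c(OCc4ccc(OCOC)cc4)cc(Br)cc3OCOC)cc2OCOC)c1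
F3 | step 15 | bis-hydrazone of F2 | COCOc1cc(OCOC)cc(C(=NN)c2c(OCc3ccc(OCOC)cc3)cc(C(=NN)c3c(OCc4ccc(OCOC)cc4)cc(Br)cc3OCOC)cc2OCOC)c1
F4 | step 15 | bis(diaryldiazomethane) from F3 | COCOc1cc(OCOC)cc(C(=[N+]=[N-])c2c(OCc3ccc(OCOC)cc3)cc(C(=[N+]=[N-])c3c(OCc4ccc(OCOC)cc4)cc(Br)cc3OCOC)cc2OCOC)c1
F5 | step 15 | (2R,3S)-6-bromo-3-{(2R,3S)-3-[3,5-bis(methoxymethoxy)phenyl]-4-(methoxymethoxy)-2-[4-(methoxymethoxy)phenyl]-2,3-dihydro-1-benzofuran-6-yl}-4-(methoxymethoxy)-2-[4-(methoxymethoxy)phenyl]-2,3-dihydro-1-benzofuran (both rings cis) | Brc1cc(OCOC)c2c(c1)O[C@@H](c1ccc(OCOC)cc1)[C@H]2c1cc(OCOC)c2c(c1)O[C@@H](c1ccc(OCOC)cc1)[C@H]2c1cc(OCOC)cc(OCOC)c1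
F6 | step 15 | 5-[(2S,3S)-6-{(2S,3S)-6-bromo-4-hydroxy-2-(4-hydroxyphenyl)-2,3-dihydro-1-benzofuran-3-yl}-4-hydroxy-2-(4-hydroxyphenyl)-2,3-dihydro-1-benzofuran-3-yl]benzene-1,3-diol | Brc1cc(O)c2c(c1)O[C@H](c1ccc(O)cc1)[C@H]2c1cc(O)c2c(c1)O[C@H](c1ccc(O)cc1)[C@H]2c1cc(O)cc(O)c1
F7 | step 6 | {[4-bromo-2-(methoxymethoxy)-6-(prop-2-en-1-yloxy)phenyl][3,5-bis(methoxymethoxy)phenyl]methoxy}(triethyl)silane | CC[Si](CC)(CC)OC(c1cc(OCOC)cc(OCOC)c1)c1c(OCC=C)cc(Br)cc1OCOC
F8 | step 6 | triethyl{[4-lithio-2-(methoxymethoxy)-6-(prop-2-en-1-yloxy)phenyl][3,5-bis(methoxymethoxy)phenyl]methoxy}silane | CC[Si](CC)(CC)OC(c1cc(OCOC)cc(OCOC)c1)c1c(OCC=C)cc([Li])cc1OCOC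
F9 | step 6 | [4-bromo-2-(methoxymethoxy)-6-(prop-2-en-1-yloxy)phenyl]{4-[[3,5-bis(methoxymethoxy)phenyl][(triethylsilyl)oxy]methyl]-3-(methoxymethoxy)-5-(prop-2-en-1-yloxy)phenyl}methanol | CC[Si](CC)(CC)OC(c1cc(OCOC)cc(OCOC)c1)c1c(OCC=C)cc(C(O)c2c(OCC=C)cc(Br)cc2OCOC)cc1OCOC
F10 | step 7 | 5-bromo-2-[{4-[[3,5-bis(methoxymethoxy)phenyl](4-methylbenzenesulfonyl)methyl]-3-(methoxymethoxy)-5-(prop-2-en-1-yloxy)phenyl}(4-methylbenzenesulfonyl)methyl]-1-(methoxymethoxy)-3-(prop-2-en-1-yloxy)benzene | Cc1ccc(S(=O)(=O)C(c2cc(OCOC)cc(OCOC)c2)c2c(OCC=C)cc(C(c3c(OCC=C)cc(Br)cc3OCOC)S(=O)(=O)c3ccc(C)cc3)cc2OCOC)cc1
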